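Everything rests on disconnecting ring Ar', the 2-hydroxy-4,6-dimethoxyphenyl ring on ketone C4, at its C1'–C2' bond. The feature exploited is that this ring, with oxygen on C2', C4' and C6' and the acyl carbon C4 on C1', is a folded 3,5,7-tricarbonyl chain. In the key step Mg(OMe)2 opens a 4-methoxy-2-pyrone, which stores that chain with the C4' methyl ether in place, and the methylene next to C4 closes onto the freed ester, building the whole arene in one operation. Precursor 14 is a 6-(2-oxoalkyl)-4-methoxy-2-pyrone already carrying the C3 amide and the C2 phenyl stereocentre, with ketone C1 masked as a methylidene group so that C2 cannot enolise.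

Key step: step 7

Labels: chain An–C1(=O)–C2H(Ph)–C3H(CONHR)–C4(=O)–Ar' (An = 4-methoxyphenyl, R = 4-benzamidobutyl); ring Ar' atoms C1' (on C4) to C6'. The target is (2R,3R) in these labels.

Assumption: C3 lies between ketone C4 and a carboxyl carbon and epimerises easily, so 7, 9, 12 and 14–18 are carried as C3 epimer mixtures (their SMILES leave C3 open) and C3 is fixed only in step 9, taking the (2R,3R) arrangement to be the thermodynamically preferred, crystallising diastereomer.

Step 1
Reactants: 1 4-ethynylanisole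
Product: 2 2-[1-(4-methoxyphenyl)ethenyl]-4,4,5,5-tetramethyl-1,3,2-dioxaborolane
Conditions: B2pin2 (1.1 equiv), CuCl (5 mol %), 1,3-dimesitylimidazolinium chloride (5 mol %), NaOtBu (10 mol %), MeOH (2 equiv), THF, −15 °C to rt
Reagents that add atoms: bis(pinacolato)diboron, CC1(C)OB(OC1(C)C)B1OC(C)(C)C(C)(C)O1
Why: Copper-catalysed protoboration of a terminal aryl alkyne, in which the boryl–copper species carrying an N-aryl carbene ligand should place boron on the aryl-bearing carbon and methanol protonates the alkenyl–copper bond, giving the 1-arylvinyl (Markovnikov) boronate, with any linear isomer removed on silica.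

Step 2
Reactants: 3 benzaldehyde; 4 Meldrum's acid (2,2-dimethyl-1,3-dioxane-4,6-dione)
Product: 5 2,2-dimethyl-5-(phenylmethylidene)-1,3-dioxane-4,6-dione
Conditions: H2O, 75 °C (product crystallises)
Reagents that add atoms: none
Why: Knoevenagel condensation of the strongly acidic cyclic malonate with a non-enolisable aldehyde, driven by precipitation of a symmetric alkylidene that has no E/Z isomers.

Step 3
Reactants: 2 2-[1-(4-methoxyphenyl)ethenyl]-4,4,5,5-tetramethyl-1,3,2-dioxaborolane; 5 2,2-dimethyl-5-(phenylmethylidene)-1,3-dioxane-4,6-dione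
Product: 6 5-[(1R)-2-(4-methoxyphenyl)-1-phenylprop-2-en-1-yl]-2,2-dimethyl-1,3-dioxane-4,6-dione
Conditions: [RhCl(C2H4)2]2 (2.5 mol %), 2,5-diphenylbicyclo[2.2.2]octa-2,5-diene (5.5 mol %, one enantiomer), KOH (20 mol %), dioxane–H2O 10:1, 30 °C, 5 added last; aq. citric acid work-up
Reagents that add atoms: none
Why: Rhodium-catalysed asymmetric conjugate addition (Hayashi–Miyaura reaction), in which the alkenyl group passes from boron to monovalent rhodium and inserts into the highly electrophilic benzylidene C=C while the C2-symmetric chiral diene steers it to the Si face of the benzylidene carbon to set C2 as R, the ligand hand being chosen to deliver this configuration and its sense confirmed on 6.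

Step 4
Reactants: 6 5-[(1R)-2-(4-methoxyphenyl)-1-phenylprop-2-en-1-yl]-2,2-dimethyl-1,3-dioxane-4,6-dione
Product: 7 (2RS,3R)-2-[(ethylsulfanyl)carbonyl]-4-(4-methoxyphenyl)-3-phenylpent-4-enoic acid
Conditions: EtSH (5 equiv), BHT (2 mol %), degassed MeCN, sealed tube, 70 °C, dark
Reagents that add atoms: ethanethiol, CCS
Why: Thiolysis of the activated cyclic diester (acyl substitution at one ring carbonyl followed by loss of acetone) should give the malonic acid half thioester without base, which avoids decarboxylation, while exclusion of oxygen and light plus a radical inhibitor keeps the thiol from adding to the styrene-type alkene.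

Step 5
Reactants: 7 (2RS,3R)-2-[(ethylsulfanyl)carbonyl]-4-(4-methoxyphenyl)-3-phenylpent-4-enoic acid; 8 4-methoxy-6-methyl-2H-pyran-2-one
Product: 12 S-ethyl (2RS,3R)-2-[(4-methoxy-2-oxo-2H-pyran-6-yl)acetyl]-4-(4-methoxyphenyl)-3-phenylpent-4-enethioate, via acid chloride 9 (not isolated), via lithiated pyrone 10 (not isolated), via acylketene 11 (not isolated)
Conditions: 7, 1-chloro-N,N,2-trimethylprop-1-en-1-amine (1.1 equiv), CH2Cl2, 0 °C; solution added to 8 (3.0 equiv) and LiN(iPr)2 (2.9 equiv), THF, −78 °C; AcOH quench at −78 °C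
Reagents that add atoms: none
Why: Claisen-type C-acylation of the lithiated 6-methyl group of the pyrone, in which the acid chloride (made under neutral conditions so that no HCl meets the electron-rich alkene) loses HCl to a first equivalent of 10 by an E1cB pathway to give ketene 11, whose unhindered sp carbon is attacked by a second equivalent of 10 to deliver 12 directly as its chelated lithium enolate, protected from further acylation.

Step 6
Reactants: 12 S-ethyl (2RS,3R)-2-[(4-methoxy-2-oxo-2H-pyran-6-yl)acetyl]-4-(4-methoxyphenyl)-3-phenylpent-4-enethioate; 13 N-(4-aminobutyl)benzamide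
Product: 14 N-[4-({(2RS,3R)-2-[(4-methoxy-2-oxo-2H-pyran-6-yl)acetyl]-4-(4-methoxyphenyl)-3-phenylpent-4-enoyl}amino)butyl]benzamide
Conditions: AgOCOCF3 (1.2 equiv), Et3N (1.5 equiv), THF, 0 °C to rt
Reagents that add atoms: none
Why: Silver-promoted aminolysis of a β-keto thioester, in which the thiophilic monovalent silver ion activates the C–S bond so that the primary amine should form the β-keto amide quickly at room temperature, faster than it can condense with the ketone or attack the pyrone.

Step 7
Reactants: 14 N-[4-({(2RS,3R)-2-[(4-methoxy-2-oxo-2H-pyran-6-yl)acetyl]-4-(4-methoxyphenyl)-3-phenylpent-4-enoyl}amino)butyl]benzamide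
Product: 16 N-[4-({(2RS,3R)-2-(2,6-dihydroxy-4-methoxybenzoyl)-4-(4-methoxyphenyl)-3-phenylpent-4-enoyl}amino)butyl]benzamide, via ring-opened keto ester 15 (not isolated)
Conditions: Mg(OMe)2 (6 equiv), MeOH, reflux; then cold aq. NH4Cl
Reagents that add atoms: none
Why: Methoxide adds to the lactone carbonyl of 14 (pyrone C2, the future C2') and the ring opens to the magnesium chelate of the (E)-3-methoxy-5,7-dioxo ester 15, whose enol ether keeps the chain ends cis as inherited from the ring, after which the chelated methylene C1' between C4 and the former pyrone C6 attacks the ester carbonyl, methoxide leaves and enolisation aromatises, forming the C1'–C2' bond and ring Ar'. The step is an intramolecular Claisen condensation, and the closest known reaction is the magnesium-alkoxide-induced cyclisation of 6-(2-oxoalkyl)-4-methoxy-2-pyrones to acylphloroglucinols. Ring Ar' closes in a 6-exo-trig mode, the attacked ester C=O lying outside the new ring. No stereocentre is formed: C2 cannot epimerise because C1 is an alkene, and C3 merely equilibrates and is settled in step 9. The step needs Claisen closure (C1' onto the ester) in preference to aldol closure (the ester α-carbon, future C3', onto ketone C4), which the magnesium template secures by holding the diketone flanking C1' as the nucleophilic enolate and which the crowded, branched C3 next to C4 reinforces. It also needs the ortho-phenoxides of 16 to leave the C3 carboxyl alone, which is why that carboxyl is a secondary amide, too poor an acyl donor to close a 4-hydroxycoumarin.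

Step 8
Reactants: 16 N-[4-({(2RS,3R)-2-(2,6-dihydroxy-4-methoxybenzoyl)-4-(4-methoxyphenyl)-3-phenylpent-4-enoyl}amino)butyl]benzamide
Product: 17 N-[4-({(2RS,3R)-2-(2-hydroxy-4,6-dimethoxybenzoyl)-4-(4-methoxyphenyl)-3-phenylpent-4-enoyl}amino)butyl]benzamide
Conditions: Me3SiCHN2 (1.2 equiv), MeOH–toluene 1:4, 0 °C to rt
Reagents that add atoms: (trimethylsilyl)diazomethane, C[Si](C)(C)C=[N+]=[N-]
Why: O-Methylation of an acidic phenol by a diazoalkane, in which the hydroxyl of the two equivalent ortho groups that is not hydrogen-bonded to C4=O is methylated and the remaining one, then locked in the six-membered chelate, should not react, so that the reaction stops at the monomethyl ether without base and without C-methylation at C3.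

Step 9
Reactants: 17 N-[4-({(2RS,3R)-2-(2-hydroxy-4,6-dimethoxybenzoyl)-4-(4-methoxyphenyl)-3-phenylpent-4-enoyl}amino)butyl]benzamide
Product: 19 N-[4-({(2R,3R)-2-(2-hydroxy-4,6-dimethoxybenzoyl)-4-(4-methoxyphenyl)-4-oxo-3-phenylbutanoyl}amino)butyl]benzamide (target CNP0208962.1), via vicinal diol 18 (not isolated)
Conditions: OsO4 (2 mol %), NaIO4 (4 equiv), 2,6-lutidine (2 equiv), dioxane–H2O 3:1, rt; then Et3N (0.2 equiv), MeOH, rt, crystallisation
Reagents that add atoms: osmium tetroxide, O=[Os](=O)(=O)=O; sodium periodate, [Na+].[O-]I(=O)(=O)=O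
Why: Lemieux–Johnson oxidation, in which catalytic dihydroxylation of the only alkene and periodate cleavage of diol 18 unmask ketone C1 with loss of formaldehyde under lutidine buffering that leaves C2–H alone, after which brief contact with a weak amine base should equilibrate only the much more acidic C3–H so that C3 settles, under control of the fixed C2 centre, in the assumed more stable (2R,3R) arrangement, collected by crystallisation while the mother liquor is re-equilibrated.

Compound list
1 | 4-ethynylanisole | C#Cc1ccc(OC)cc1 | starting material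
2 | 2-[1-(4-methoxyphenyl)ethenyl]-4,4,5,5-tetramethyl-1,3,2-dioxaborolane | C=C(B1OC(C)(C)C(C)(C)O1)c1ccc(OC)cc1 | intermediate
3 | benzaldehyde | O=Cc1ccccc1 | starting material
4 | Meldrum's acid (2,2-dimethyl-1,3-dioxane-4,6-dione) | CC1(C)OC(=O)CC(=O)O1 | starting material
5 | 2,2-dimethyl-5-(phenylmethylidene)-1,3-dioxane-4,6-dione | CC1(C)OC(=O)C(=Cc2ccccc2)C(=O)O1 | intermediate
6 | 5-[(1R)-2-(4-methoxyphenyl)-1-phenylprop-2-en-1-yl]-2,2-dimethyl-1,3-dioxane-4,6-dione | C=C(c1ccc(OC)cc1)[C@@H](c1ccccc1)C1C(=O)OC(C)(C)OC1=O | intermediate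
7 | (2RS,3R)-2-[(ethylsulfanyl)carbonyl]-4-(4-methoxyphenyl)-3-phenylpent-4-enoic acid | C=C(c1ccc(OC)cc1)[C@@H](c1ccccc1)C(C(=O)O)C(=O)SCC | intermediate
8 | 4-methoxy-6-methyl-2H-pyran-2-one | CC1=CC(OC)=CC(=O)O1 | starting material
9 | S-ethyl (2RS,3R)-2-(chlorocarbonyl)-4-(4-methoxyphenyl)-3-phenylpent-4-enethioate | C=C(c1ccc(OC)cc1)[C@@H](c1ccccc1)C(C(=O)Cl)C(=O)SCC | intermediate
10 | 6-(lithiomethyl)-4-methoxy-2H-pyran-2-one | [Li]CC1=CC(OC)=CC(=O)O1 | intermediate
11 | S-ethyl (3R)-4-(4-methoxyphenyl)-2-(oxomethylidene)-3-phenylpent-4-enethioate | C=C(c1ccc(OC)cc1)[C@@H](c1ccccc1)C(=C=O)C(=O)SCC | intermediate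
12 | S-ethyl (2RS,3R)-2-[(4-methoxy-2-oxo-2H-pyran-6-yl)acetyl]-4-(4-methoxyphenyl)-3-phenylpent-4-enethioate | C=C(c1ccc(OC)cc1)[C@@H](c1ccccc1)C(C(=O)SCC)C(=O)CC1=CC(OC)=CC(=O)O1 | intermediate
13 | N-(4-aminobutyl)benzamide | NCCCCNC(=O)c1ccccc1 | starting material
14 | N-[4-({(2RS,3R)-2-[(4-methoxy-2-oxo-2H-pyran-6-yl)acetyl]-4-(4-methoxyphenyl)-3-phenylpent-4-enoyl}amino)butyl]benzamide | C=C(c1ccc(OC)cc1)[C@@H](c1ccccc1)C(C(=O)NCCCCNC(=O)c1ccccc1)C(=O)CC1=CC(OC)=CC(=O)O1 | intermediate
15 | methyl (3E,8RS,9R)-8-{[4-(benzoylamino)butyl]carbamoyl}-3-methoxy-10-(4-methoxyphenyl)-5,7-dioxo-9-phenylundeca-3,10-dienoate (as magnesium chelate) | C=C(c1ccc(OC)cc1)[C@@H](c1ccccc1)C(C(=O)NCCCCNC(=O)c1ccccc1)C(=O)CC(=O)/C=C(/OC)CC(=O)OC | intermediate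
16 | N-[4-({(2RS,3R)-2-(2,6-dihydroxy-4-methoxybenzoyl)-4-(4-methoxyphenyl)-3-phenylpent-4-enoyl}amino)butyl]benzamide | C=C(c1ccc(OC)cc1)[C@@H](c1ccccc1)C(C(=O)NCCCCNC(=O)c1ccccc1)C(=O)c1c(O)cc(OC)cc1O | intermediate
17 | N-[4-({(2RS,3R)-2-(2-hydroxy-4,6-dimethoxybenzoyl)-4-(4-methoxyphenyl)-3-phenylpent-4-enoyl}amino)butyl]benzamide | C=C(c1ccc(OC)cc1)[C@@H](c1ccccc1)C(C(=O)NCCCCNC(=O)c1ccccc1)C(=O)c1c(O)cc(OC)cc1OC | intermediate
18 | N-[4-({(2RS,3R,4RS)-4,5-dihydroxy-2-(2-hydroxy-4,6-dimethoxybenzoyl)-4-(4-methoxyphenyl)-3-phenylpentanoyl}amino)butyl]benzamide | OCC(O)(c1ccc(OC)cc1)[C@@H](c1ccccc1)C(C(=O)NCCCCNC(=O)c1ccccc1)C(=O)c1c(O)cc(OC)cc1OC | intermediate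
19 | N-[4-({(2R,3R)-2-(2-hydroxy-4,6-dimethoxybenzoyl)-4-(4-methoxyphenyl)-4-oxo-3-phenylbutanoyl}amino)butyl]benzamide | COc1ccc(C(=O)[C@@H](c2ccccc2)[C@@H](C(=O)NCCCCNC(=O)c2ccccc2)C(=O)c2c(O)cc(OC)cc2OC)cc1 | target

Total step count: 9.
Longest linear sequence: 8 steps (1 → 2 → 6 → 7 → 12 → 14 → 16 → 17 → 19; the branch 3 + 4 → 5 is one further step).

Steps most likely to fail

Step 7. The opened chain may close in the aldol mode, fragment by retro-Claisen attack of methoxide, or a ring phenoxide may displace the amine from the C3 amide. The fallback brings ring Ar' in intact instead of building it. It sets out from 7 and comes back at 17. Acid 7 is converted into acid chloride 9 as in step 5 and added at −78 °C to 2,4,6-trimethoxyphenyllithium F1 (from 1,3,5-trimethoxybenzene and n-BuLi, 2.2 equiv, THF). One equivalent generates ketene 11 and the second adds to it, giving S-ethyl (2RS,3R)-4-(4-methoxyphenyl)-3-phenyl-2-(2,4,6-trimethoxybenzoyl)pent-4-enethioate F2. Silver-promoted aminolysis with 13 under the conditions of step 6 should give N-[4-({(2RS,3R)-4-(4-methoxyphenyl)-3-phenyl-2-(2,4,6-trimethoxybenzoyl)pent-4-enoyl}amino)butyl]benzamide F3. MgI2 etherate in toluene then cleaves, with chelation assistance, one methyl ether ortho to the ketone carbonyl and returns 17.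

Step 5. Proton transfer from the malonyl C–H may outrun carbon–carbon bond formation, or a second acylation or attack at the thioester may intervene. The fallback replaces the strongly basic carbanion by a soft magnesium enolate carrying a traceless ester. It sets out from 8 (and uses 9, made from 7 as in step 5) and comes back at 12. Pyrone 8 is lithiated with LiN(iPr)2 (2 equiv) and treated with allyl chloroformate to give prop-2-en-1-yl (4-methoxy-2-oxo-2H-pyran-6-yl)acetate F4. Its enolate, formed with MgCl2 and pyridine in CH2Cl2 at 0 °C, is C-acylated by 9 to give prop-2-en-1-yl (4RS,5R)-4-[(ethylsulfanyl)carbonyl]-2-(4-methoxy-2-oxo-2H-pyran-6-yl)-6-(4-methoxyphenyl)-3-oxo-5-phenylhept-6-enoate F5. Pd(PPh3)4 (5 mol %) and morpholine in THF at 0 °C then remove the allyl group, and the acid loses CO2 to return 12.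

Step 3. Catalyst turnover may stall because the acidic product ties up the hydroxo–rhodium species, the acceptor may be lost by hydrolytic retro-condensation, or facial selectivity may be insufficient. The fallback uses a singly activated E-enoate, for which the facial model is well established, and builds the second carboxyl afterwards. It sets out from 2 and comes back at 7. Boronate 2 is added to methyl (E)-cinnamate with [Rh(OH)((R)-binap)]2 in dioxane–H2O at 50 °C, which should give methyl (3R)-4-(4-methoxyphenyl)-3-phenylpent-4-enoate F6. Me2AlSEt (from AlMe3 and EtSH, CH2Cl2) converts this into S-ethyl (3R)-4-(4-methoxyphenyl)-3-phenylpent-4-enethioate F7. Enolisation with LiN(SiMe3)2 in THF at −78 °C, carboxylation with CO2 and cold acidification return 7.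

Further compounds
F1 | step 7 | 2,4,6-trimethoxyphenyllithium | [Li]c1c(OC)cc(OC)cc1OC
F2 | step 7 | S-ethyl (2RS,3R)-4-(4-methoxyphenyl)-3-phenyl-2-(2,4,6-trimethoxybenzoyl)pent-4-enethioate | C=C(c1ccc(OC)cc1)[C@@H](c1ccccc1)C(C(=O)SCC)C(=O)c1c(OC)cc(OC)cc1OC
F3 | step 7 | N-[4-({(2RS,3R)-4-(4-methoxyphenyl)-3-phenyl-2-(2,4,6-trimethoxybenzoyl)pent-4-enoyl}amino)butyl]benzamide | C=C(c1ccc(OC)cc1)[C@@H](c1ccccc1)C(C(=O)NCCCCNC(=O)c1ccccc1)C(=O)c1c(OC)cc(OC)cc1OC
F4 | step 5 | prop-2-en-1-yl (4-methoxy-2-oxo-2H-pyran-6-yl)acetate | C=CCOC(=O)CC1=CC(OC)=CC(=O)O1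
F5 | step 5 | prop-2-en-1-yl (4RS,5R)-4-[(ethylsulfanyl)carbonyl]-2-(4-methoxy-2-oxo-2H-pyran-6-yl)-6-(4-methoxyphenyl)-3-oxo-5-phenylhept-6-enoate | C=C(c1ccc(OC)cc1)[C@@H](c1ccccc1)C(C(=O)SCC)C(=O)C(C(=O)OCC=C)C1=CC(OC)=CC(=O)O1
F6 | step 3 | methyl (3R)-4-(4-methoxyphenyl)-3-phenylpent-4-enoate | C=C(c1ccc(OC)cc1)[C@@H](c1ccccc1)CC(=O)OC
F7 | step 3 | S-ethyl (3R)-4-(4-methoxyphenyl)-3-phenylpent-4-enethioate | C=C(c1ccc(OC)cc1)[C@@H](c1ccccc1)CC(=O)SCC
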